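## Retrosynthetic overview

1. The target is reached by O-debenzylation of its 7,4'-di-O-benzyl ether (upper unit protected, lower unit free).
2. The interflavan C4–C8 bond is cut next: Friedel–Crafts alkylation of bought (−)-epiafzelechin, which carries both lower stereocenters, by a flavan-4-yl cation. Attack anti to the C2 aryl group sets C4 trans to C2.
3. Upper ring C (O1–C2 and C3–C4 bonds) is the key ring: inverse-electron-demand hetero-Diels–Alder [4+2] of an α-methoxy o-quinone methide (from 4-(benzyloxy)-2-hydroxybenzaldehyde and trimethyl orthoformate) with 4-(benzyloxy)styrene.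
4. Ring order: upper ring C is the only ring made (step 1); all aromatic rings and the lower ring C are bought. The cycloaddition gives the upper unit racemic at C2, so the (2S) series is separated as a diastereomer after coupling to the enantiopure lower unit.

Assumption: (−)-epiafzelechin, the (2R,3R)-configured natural flavan-3-ol, is bought enantiopure.

## Route

Step 1
Reactants: 1 4-(benzyloxy)-2-hydroxybenzaldehyde; 2 4-(benzyloxy)styrene
Product: 5 racemic 7-(benzyloxy)-2-[4-(benzyloxy)phenyl]-4-methoxychromane (2,4-cis/trans mixture), via dimethyl acetal 3 (not isolated), via methoxy o-quinone methide 4 (not isolated)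
Conditions: HC(OMe)3 (1.5 equiv), 2 (2 equiv, slow addition), Sc(OTf)3 (5 mol %), CH2Cl2, 0 °C to rt
Reagents that add atoms: trimethyl orthoformate, COC(OC)OC
Why: The acid converts 1 into acetal 3, which loses methanol to the α-methoxy o-quinone methide 4; this electron-poor 1-oxadiene adds the electron-rich styrene in an inverse-electron-demand hetero-Diels–Alder [4+2] cycloaddition (styrene CH2 to the methide carbon, benzylic carbon to oxygen), closing ring C with C2 and C4 racemic; C4 is erased in step 2 and the C2 antipodes are separated there as diastereomers.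

Step 2
Reactants: 5 racemic 7-(benzyloxy)-2-[4-(benzyloxy)phenyl]-4-methoxychromane; 6 (−)-epiafzelechin
Product: 8 (2R,3R)-8-{(2S,4R)-7-(benzyloxy)-2-[4-(benzyloxy)phenyl]-3,4-dihydro-2H-chromen-4-yl}-2-(4-hydroxyphenyl)-3,4-dihydro-2H-chromene-3,5,7-triol, via flavan-4-yl cation 7 (not isolated)
Conditions: 6 (3 equiv, excess recovered), TsOH·H2O (10 mol %), 1,4-dioxane, rt; silica gel chromatography, then achiral C18 HPLC
Reagents that add atoms: none
Why: Acid ionises the 4-methoxy group to cation 7 (stabilised by O1 and the 7-benzyloxy group), which alkylates the most nucleophilic position of 6 (C8 of the phloroglucinol-type ring A) in a Friedel–Crafts reaction; pseudo-axial attack anti to the equatorial C2 aryl group sets C4 trans to C2, so the (2S)-cation gives (2S,4R)-configured 8, while the (2R)-cation gives the (2R,4S) diastereomer, which is removed by chromatography together with the minor C6-linked and 2,4-cis isomers.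

Step 3
Reactants: 8 the 7,4'-di-O-benzyl dimer from step 2
Product: 9 (2R,3R)-8-[(2S,4R)-7-hydroxy-2-(4-hydroxyphenyl)-3,4-dihydro-2H-chromen-4-yl]-2-(4-hydroxyphenyl)-3,4-dihydro-2H-chromene-3,5,7-triol
Conditions: H2 (1 atm), Pd(OH)2/C (20 wt %), THF/MeOH 1:1, rt
Reagents that add atoms: none
Why: Catalytic hydrogenolysis cleaves only the two aryl benzyl ethers; the cyclic benzylic C2–O1 ethers and the doubly benzylic C4–C8 bond are not cleaved at room temperature and 1 atm, so the four stereocenters are untouched.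

## Compound list

1 | 4-(benzyloxy)-2-hydroxybenzaldehyde | O=Cc1ccc(OCc2ccccc2)cc1O | starting material
2 | 4-(benzyloxy)styrene (1-(benzyloxy)-4-ethenylbenzene) | C=Cc1ccc(OCc2ccccc2)cc1 | starting material
3 | 5-(benzyloxy)-2-(dimethoxymethyl)phenol (not isolated) | COC(OC)c1ccc(OCc2ccccc2)cc1O | intermediate
4 | (6E)-3-(benzyloxy)-6-(methoxymethylidene)cyclohexa-2,4-dien-1-one (not isolated) | CO/C=C1\C=CC(OCc2ccccc2)=CC1=O | intermediate
5 | 7-(benzyloxy)-2-[4-(benzyloxy)phenyl]-4-methoxychromane (racemic, 2,4-cis/trans mixture, no stereodescriptors) | COC1CC(c2ccc(OCc3ccccc3)cc2)Oc2cc(OCc3ccccc3)ccc12 | intermediate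
6 | (−)-epiafzelechin, (2R,3R)-2-(4-hydroxyphenyl)-3,4-dihydro-2H-chromene-3,5,7-triol | Oc1cc(O)c2c(c1)O[C@H](c1ccc(O)cc1)[C@H](O)C2 | starting material
7 | 7-(benzyloxy)-2-[4-(benzyloxy)phenyl]chroman-4-ylium (racemic at C2, not isolated) | [CH+]1CC(c2ccc(OCc3ccccc3)cc2)Oc2cc(OCc3ccccc3)ccc12 | intermediate
8 | (2R,3R)-8-{(2S,4R)-7-(benzyloxy)-2-[4-(benzyloxy)phenyl]-3,4-dihydro-2H-chromen-4-yl}-2-(4-hydroxyphenyl)-3,4-dihydro-2H-chromene-3,5,7-triol | c1ccccc1COc1ccc([C@@H]2C[C@@H](c3c(O)cc(O)c4c3O[C@H](c3ccc(O)cc3)[C@H](O)C4)c3ccc(OCc5ccccc5)cc3O2)cc1 | intermediate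
9 | (2R,3R)-8-[(2S,4R)-7-hydroxy-2-(4-hydroxyphenyl)-3,4-dihydro-2H-chromen-4-yl]-2-(4-hydroxyphenyl)-3,4-dihydro-2H-chromene-3,5,7-triol; upper 2,4-trans flavan linked C4 to C8 of (−)-epiafzelechin | Oc1ccc([C@@H]2C[C@@H](c3c(O)cc(O)c4c3O[C@H](c3ccc(O)cc3)[C@H](O)C4)c3ccc(O)cc3O2)cc1 | target

## Step count and risks

Total step count: 3. Longest linear sequence: 3 steps (1 → 5 → 8 → 9).

The three steps most likely to fail are step 2, step 1 and step 3, in that order.

**Step 2.** This is the weakest point. Because 5 is racemic at C2, at most half of the trans-coupled material is 8, and the C6-linked and 2,4-cis isomers must also be separated. The fallback sets out from 6 and comes back to the route at 9. It buys the upper C2 stereocenter instead of separating it: bought (2S)-liquiritigenin (O=C1C[C@@H](c2ccc(O)cc2)Oc2cc(O)ccc12) is reduced with NaBH4 in EtOH at 0 °C to the 2,4-cis flavan-4-ol (2S,4S)-2-(4-hydroxyphenyl)-3,4-dihydro-2H-chromene-4,7-diol F4. F4 and 6 (3 equiv) are then condensed in 0.1 M HCl in dioxane–water at rt. The (2S)-configured 4-cation is attacked anti to its C2 aryl group by C8 of 6 and gives 9 directly, without protecting groups.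

**Step 1.** The Lewis acid can start cationic oligomerisation of the electron-rich styrene or re-ionise 5 at C4. The fallback sets out from 1 and comes back to the route at 8, entering through cation 7:
- Claisen–Schmidt condensation of 1 with bought 4'-(benzyloxy)acetophenone (CC(=O)c1ccc(OCc2ccccc2)cc1) in KOH/EtOH gives (E)-3-[4-(benzyloxy)-2-hydroxyphenyl]-1-[4-(benzyloxy)phenyl]prop-2-en-1-one F1.
- 1,2-Reduction with NaBH4 and CeCl3·7H2O in MeOH at 0 °C gives (E)-3-[4-(benzyloxy)-2-hydroxyphenyl]-1-[4-(benzyloxy)phenyl]prop-2-en-1-ol F2.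
- TsOH (cat.) in toluene at 50 °C dehydrates F2 to a vinyl o-quinone methide, which closes by oxa-6π-electrocyclisation to racemic 7-(benzyloxy)-2-[4-(benzyloxy)phenyl]-2H-chromene F3.
- Under the conditions of step 2, F3 is protonated at C3 to cation 7 and trapped by 6 to give 8.

**Step 3.** Hydrogenolysis could be slowed by the polyphenol or could open a benzylic C2–O1 bond. The fallback sets out from 8 and comes back to the route at 9. It replaces reductive cleavage by Lewis-acid debenzylation with a cation scavenger: BCl3 (6 equiv) and pentamethylbenzene (10 equiv) in CH2Cl2 at −78 °C, quenched with MeOH. It makes no compound that is not already listed (none F0).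

## Further compounds

F1 | step 1 | (E)-3-[4-(benzyloxy)-2-hydroxyphenyl]-1-[4-(benzyloxy)phenyl]prop-2-en-1-one | O=C(/C=C/c1ccc(OCc2ccccc2)cc1O)c1ccc(OCc2ccccc2)cc1
F2 | step 1 | (E)-3-[4-(benzyloxy)-2-hydroxyphenyl]-1-[4-(benzyloxy)phenyl]prop-2-en-1-ol (racemic) | OC(/C=C/c1ccc(OCc2ccccc2)cc1O)c1ccc(OCc2ccccc2)cc1
F3 | step 1 | 7-(benzyloxy)-2-[4-(benzyloxy)phenyl]-2H-chromene (racemic) | C1(c2ccc(OCc3ccccc3)cc2)C=Cc2ccc(OCc3ccccc3)cc2O1
F4 | step 2 | (2S,4S)-2-(4-hydroxyphenyl)-3,4-dihydro-2H-chromene-4,7-diol | O[C@H]1C[C@@H](c2ccc(O)cc2)Oc2cc(O)ccc12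
F0 | step 3 | none | none
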